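**Assumption:** the target has no stereocentres, so there is no enantiomer to control; intermediates 3–5 are racemic mixtures whose stereocentres are erased on aromatisation. Locants on both benzoate rings use C1 = carboxyl carbon and C6 = pentyl-bearing carbon throughout.

## Retrosynthetic overview

1. Target 19 ⇐ tribenzyl-protected diaryl ether 18 by one global hydrogenolysis; the ring A methyl ester stays.
2. 18 ⇐ Ullmann C–O coupling of ring A aryl bromide 10 with ring B phenol 17.
3. 10 and 17 ⇐ the same resorcylate, methyl olivetolate 6 (ring A: 4-O-benzyl, OH → OTf → Bpin → Br; ring B: 4-O-methyl, methyl → benzyl ester, C5 Br → Bpin → OH).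
4. 6 ⇐ cyclohexane-1,3-dione 4 ⇐ Michael addition of dimethyl malonate 1 to (E)-non-3-en-2-one 2 (key C–C bond), then Dieckmann closure.
5. Ring order: the carbocycle is built once (Michael → Dieckmann → aromatise) and used as both ring A and ring B; the diaryl ether is joined last.

## Route

**Step 1**
Reactants: 1 dimethyl malonate; 2 (E)-non-3-en-2-one
Product: 4 methyl 2,4-dioxo-6-pentylcyclohexane-1-carboxylate, via Michael adduct 3 (not isolated)
Conditions: NaOMe (1.1 equiv), MeOH, reflux; then aq. HCl, 0 °C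
Reagents that add atoms: none
Why: Michael addition of the malonate anion to the enone, then an intramolecular Claisen (Dieckmann) condensation of the methyl-ketone enolate onto a malonate ester, driven by the stabilised 1,3-dione enolate; the stereocentres are racemic and are destroyed in step 2.

**Step 2**
Reactants: 4 methyl 2,4-dioxo-6-pentylcyclohexane-1-carboxylate
Product: 6 methyl 2,4-dihydroxy-6-pentylbenzoate, via bromo dione 5 (not isolated)
Conditions: Br2 (1.0 equiv), DMF, 0 °C then 80 °C
Reagents that add atoms: none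
Why: halogenation–dehydrohalogenation aromatisation, in which α-bromination of the 1,3-dione is followed by thermal loss of HBr and tautomerisation to the resorcinol.

**Step 3**
Reactants: 6 methyl 2,4-dihydroxy-6-pentylbenzoate
Product: 7 methyl 4-(benzyloxy)-2-hydroxy-6-pentylbenzoate
Conditions: BnBr (1.05 equiv), K2CO3 (1.1 equiv), acetone, reflux
Reagents that add atoms: benzyl bromide, BrCc1ccccc1
Why: Williamson etherification that is selective for the 4-OH because the 2-OH is hydrogen-bonded to the ester and much less nucleophilic.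

**Step 4**
Reactants: 7 methyl 4-(benzyloxy)-2-hydroxy-6-pentylbenzoate
Product: 8 methyl 4-(benzyloxy)-6-pentyl-2-[(trifluoromethanesulfonyl)oxy]benzoate
Conditions: Tf2O (1.2 equiv), pyridine, CH2Cl2, 0 °C to rt
Reagents that add atoms: trifluoromethanesulfonic anhydride, O=S(=O)(OS(=O)(=O)C(F)(F)F)C(F)(F)F
Why: O-sulfonylation of the remaining phenol turns the ring A oxygen into a cross-coupling leaving group.

**Step 5**
Reactants: 8 methyl 4-(benzyloxy)-6-pentyl-2-[(trifluoromethanesulfonyl)oxy]benzoate
Product: 9 methyl 4-(benzyloxy)-6-pentyl-2-(4,4,5,5-tetramethyl-1,3,2-dioxaborolan-2-yl)benzoate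
Conditions: B2pin2 (1.3 equiv), PdCl2(dppf) (5 mol%, dppf = 1,1'-bis(diphenylphosphino)ferrocene), KOAc (3 equiv), dioxane, 90 °C
Reagents that add atoms: bis(pinacolato)diboron, CC1(C)OB(OC1(C)C)B1OC(C)(C)C(C)(C)O1
Why: Miyaura borylation, in which the aryl triflate adds oxidatively to zerovalent palladium and acetate-assisted transmetalation delivers the boryl group; esters and benzyl ethers are inert.

**Step 6**
Reactants: 9 methyl 4-(benzyloxy)-6-pentyl-2-(4,4,5,5-tetramethyl-1,3,2-dioxaborolan-2-yl)benzoate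
Product: 10 methyl 4-(benzyloxy)-2-bromo-6-pentylbenzoate
Conditions: CuBr2 (3 equiv), MeOH/H2O 1:1, 80 °C
Reagents that add atoms: CuBr2, Br[Cu]Br
Why: copper-mediated ipso-bromodeboronation replaces boron by bromine at the same carbon, giving the ortho-ester-activated aryl bromide needed for the Ullmann step.

**Step 7**
Reactants: 6 methyl 2,4-dihydroxy-6-pentylbenzoate
Product: 11 methyl 2-hydroxy-4-methoxy-6-pentylbenzoate
Conditions: MeI (1.1 equiv), K2CO3 (1.1 equiv), acetone, reflux
Reagents that add atoms: iodomethane, CI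
Why: Williamson methylation with the same chelation-controlled selectivity for the 4-OH as in step 3.

**Step 8**
Reactants: 11 methyl 2-hydroxy-4-methoxy-6-pentylbenzoate
Product: 12 2-hydroxy-4-methoxy-6-pentylbenzoic acid
Conditions: KOH (10 equiv), DMSO/H2O 4:1, 80 °C; then cold 1 M HCl to pH 2
Reagents that add atoms: potassium hydroxide, [K+].[OH-]
Why: saponification of the hindered di-ortho-substituted ester needs poorly solvated hydroxide in DMSO, and cold acidification avoids decarboxylation of the salicylic acid.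

**Step 9**
Reactants: 12 2-hydroxy-4-methoxy-6-pentylbenzoic acid
Product: 13 benzyl 2-(benzyloxy)-4-methoxy-6-pentylbenzoate
Conditions: BnBr (2.5 equiv), K2CO3 (3 equiv), DMF, rt then 60 °C
Reagents that add atoms: benzyl bromide, BrCc1ccccc1
Why: double O-alkylation (carboxylate first, then the chelated phenol under forcing conditions) installs a benzyl ester and benzyl ether that both come off by hydrogenolysis at the end.

**Step 10**
Reactants: 13 benzyl 2-(benzyloxy)-4-methoxy-6-pentylbenzoate
Product: 14 benzyl 2-(benzyloxy)-5-bromo-4-methoxy-6-pentylbenzoate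
Conditions: NBS (1.05 equiv), MeCN, 0 °C to rt, dark
Reagents that add atoms: N-bromosuccinimide, O=C1CCC(=O)N1Br
Why: electrophilic aromatic bromination goes to C5 (para to the 2-benzyloxy, ortho to the 4-methoxy) rather than C3 between the two alkoxy groups, as is usual for 5-alkylresorcinol diethers.

**Step 11**
Reactants: 14 benzyl 2-(benzyloxy)-5-bromo-4-methoxy-6-pentylbenzoate
Product: 15 benzyl 2-(benzyloxy)-4-methoxy-6-pentyl-5-(4,4,5,5-tetramethyl-1,3,2-dioxaborolan-2-yl)benzoate
Conditions: pinacolborane (2 equiv), PdCl2(MeCN)2 (4 mol%), SPhos (2-dicyclohexylphosphino-2',6'-dimethoxybiphenyl, 8 mol%), Et3N (3 equiv), dioxane, 100 °C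
Reagents that add atoms: pinacolborane, CC1(C)OBOC1(C)C
Why: palladium-catalysed Miyaura-type borylation with the bulky, electron-rich SPhos ligand, a system that handles di-ortho-substituted electron-rich aryl bromides and tolerates esters.

**Step 12**
Reactants: 15 benzyl 2-(benzyloxy)-4-methoxy-6-pentyl-5-(4,4,5,5-tetramethyl-1,3,2-dioxaborolan-2-yl)benzoate
Product: 17 benzyl 2-(benzyloxy)-5-hydroxy-4-methoxy-6-pentylbenzoate, via aryl pinacol borate 16 (not isolated)
Conditions: Oxone (2KHSO5·KHSO4·K2SO4, 1.1 equiv KHSO5), acetone/H2O, 0 °C to rt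
Reagents that add atoms: potassium peroxymonosulfate (KHSO5), [K+].[O-]S(=O)(=O)OO
Why: oxidative boron-to-oxygen 1,2-aryl migration and hydrolysis of the resulting borate give the phenol under near-neutral conditions that leave the benzyl ester untouched.

**Step 13**
Reactants: 10 methyl 4-(benzyloxy)-2-bromo-6-pentylbenzoate; 17 benzyl 2-(benzyloxy)-5-hydroxy-4-methoxy-6-pentylbenzoate
Product: 18 benzyl 2-(benzyloxy)-5-[5-(benzyloxy)-2-(methoxycarbonyl)-3-pentylphenoxy]-4-methoxy-6-pentylbenzoate
Conditions: CuI (10 mol%), picolinic acid (20 mol%), K3PO4 (2 equiv), DMSO, 90 °C, Ar (10 used at 1.2 equiv)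
Reagents that add atoms: none
Why: Ullmann diaryl ether synthesis catalysed by monovalent copper, where the bromide is activated by its ortho ester and the picolinic acid ligand is suited to hindered phenoxides.

**Step 14**
Reactants: 18 benzyl 2-(benzyloxy)-5-[5-(benzyloxy)-2-(methoxycarbonyl)-3-pentylphenoxy]-4-methoxy-6-pentylbenzoate
Product: 19 epiphorellic acid 1, 2-hydroxy-5-[5-hydroxy-2-(methoxycarbonyl)-3-pentylphenoxy]-4-methoxy-6-pentylbenzoic acid
Conditions: H2 (1 atm), 10% Pd/C, EtOAc, rt
Reagents that add atoms: none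
Why: catalytic hydrogenolysis removes both benzyl ethers and the benzyl ester in one operation while the methyl ester, methyl ether and diaryl ether are inert.

## Compound list

1 | dimethyl malonate | COC(=O)CC(=O)OC | starting material
2 | (E)-non-3-en-2-one | CCCCC/C=C/C(C)=O | starting material
3 | dimethyl 2-(2-oxononan-4-yl)propanedioate (Michael adduct, racemic) | CCCCCC(CC(C)=O)C(C(=O)OC)C(=O)OC | intermediate (not isolated)
4 | methyl 2,4-dioxo-6-pentylcyclohexane-1-carboxylate (racemic diastereomer mixture; exists largely as the enol methyl 2-hydroxy-4-oxo-6-pentylcyclohex-2-ene-1-carboxylate) | CCCCCC1CC(=O)CC(=O)C1C(=O)OC | intermediate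
5 | methyl 3-bromo-2,4-dioxo-6-pentylcyclohexane-1-carboxylate (racemic) | CCCCCC1CC(=O)C(Br)C(=O)C1C(=O)OC | intermediate (not isolated)
6 | methyl 2,4-dihydroxy-6-pentylbenzoate (methyl olivetolate) | CCCCCc1cc(O)cc(O)c1C(=O)OC | intermediate
7 | methyl 4-(benzyloxy)-2-hydroxy-6-pentylbenzoate | CCCCCc1cc(OCc2ccccc2)cc(O)c1C(=O)OC | intermediate
8 | methyl 4-(benzyloxy)-6-pentyl-2-[(trifluoromethanesulfonyl)oxy]benzoate | CCCCCc1cc(OCc2ccccc2)cc(OS(=O)(=O)C(F)(F)F)c1C(=O)OC | intermediate
9 | methyl 4-(benzyloxy)-6-pentyl-2-(4,4,5,5-tetramethyl-1,3,2-dioxaborolan-2-yl)benzoate | CCCCCc1cc(OCc2ccccc2)cc(B2OC(C)(C)C(C)(C)O2)c1C(=O)OC | intermediate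
10 | methyl 4-(benzyloxy)-2-bromo-6-pentylbenzoate | CCCCCc1cc(OCc2ccccc2)cc(Br)c1C(=O)OC | intermediate
11 | methyl 2-hydroxy-4-methoxy-6-pentylbenzoate | CCCCCc1cc(OC)cc(O)c1C(=O)OC | intermediate
12 | 2-hydroxy-4-methoxy-6-pentylbenzoic acid | CCCCCc1cc(OC)cc(O)c1C(=O)O | intermediate
13 | benzyl 2-(benzyloxy)-4-methoxy-6-pentylbenzoate | CCCCCc1cc(OC)cc(OCc2ccccc2)c1C(=O)OCc1ccccc1 | intermediate
14 | benzyl 2-(benzyloxy)-5-bromo-4-methoxy-6-pentylbenzoate | CCCCCc1c(Br)c(OC)cc(OCc2ccccc2)c1C(=O)OCc1ccccc1 | intermediate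
15 | benzyl 2-(benzyloxy)-4-methoxy-6-pentyl-5-(4,4,5,5-tetramethyl-1,3,2-dioxaborolan-2-yl)benzoate | CCCCCc1c(B2OC(C)(C)C(C)(C)O2)c(OC)cc(OCc2ccccc2)c1C(=O)OCc1ccccc1 | intermediate
16 | benzyl 2-(benzyloxy)-4-methoxy-6-pentyl-5-[(4,4,5,5-tetramethyl-1,3,2-dioxaborolan-2-yl)oxy]benzoate | CCCCCc1c(OB2OC(C)(C)C(C)(C)O2)c(OC)cc(OCc2ccccc2)c1C(=O)OCc1ccccc1 | intermediate (not isolated)
17 | benzyl 2-(benzyloxy)-5-hydroxy-4-methoxy-6-pentylbenzoate | CCCCCc1c(O)c(OC)cc(OCc2ccccc2)c1C(=O)OCc1ccccc1 | intermediate
18 | benzyl 2-(benzyloxy)-5-[5-(benzyloxy)-2-(methoxycarbonyl)-3-pentylphenoxy]-4-methoxy-6-pentylbenzoate | CCCCCc1cc(OCc2ccccc2)cc(Oc2c(OC)cc(OCc3ccccc3)c(C(=O)OCc3ccccc3)c2CCCCC)c1C(=O)OC | intermediate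
19 | epiphorellic acid 1, 2-hydroxy-5-[5-hydroxy-2-(methoxycarbonyl)-3-pentylphenoxy]-4-methoxy-6-pentylbenzoic acid (achiral) | CCCCCc1cc(O)cc(Oc2c(OC)cc(O)c(C(=O)O)c2CCCCC)c1C(=O)OC | target

## Step count and risk

Total steps: 14 (steps 1–2 common, 3–6 ring A, 7–12 ring B, 13–14 union and deprotection).
Longest linear sequence: 10 steps (1, 2, 7, 8, 9, 10, 11, 12, 13, 14).

**Step 13 (Ullmann coupling of a di-ortho-substituted phenol).** The risk is slow coupling with protodebromination of 10. The fallback changes from halide substitution to an oxidative boron-to-oxygen aryl transfer (Chan–Lam–Evans coupling). It sets out from boronate 9, so steps 6 and 13 are bypassed. The pinacol ester is cleaved with NaIO4 and NH4OAc in acetone/water to give [5-(benzyloxy)-2-(methoxycarbonyl)-3-pentylphenyl]boronic acid F1. F1 (2 equiv) is then stirred with phenol 17, Cu(OAc)2 (1 equiv), pyridine and 4 Å molecular sieves in CH2Cl2 under air at rt. This comes back to the route at 18.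

**Step 11 (borylation of the di-ortho-substituted, electron-rich bromide 14).** The risk is hydrodebromination back to 13 or no conversion. The fallback installs the C5 oxygen by C-formylation and Dakin-type Baeyer–Villiger oxidation instead of through a carbon–boron bond. It sets out from 13, so steps 10–12 are bypassed. Rieche formylation (Cl2CHOMe, AgOTf, CH2Cl2, −78 °C, mild enough for the benzyl groups) at C5 gives benzyl 2-(benzyloxy)-5-formyl-4-methoxy-6-pentylbenzoate F2. mCPBA in CH2Cl2 with NaHCO3 buffer then converts this electron-rich aldehyde into the aryl formate benzyl 2-(benzyloxy)-5-(formyloxy)-4-methoxy-6-pentylbenzoate F3. Brief K2CO3/MeOH at 0 °C methanolyses the formate and comes back to the route at 17.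

**Step 8 (saponification of the hindered ester 11).** The risk is incomplete hydrolysis, or decarboxylation of the free salicylic acid 12 on acidification. The fallback protects the phenol first and cleaves the ester by SN2 attack at the O-methyl carbon rather than at the acyl carbon. It sets out from 11. BnBr, K2CO3 and DMF at 60 °C give methyl 2-(benzyloxy)-4-methoxy-6-pentylbenzoate F4. LiSPr (lithium propane-1-thiolate) in DMPU at rt to 50 °C removes the ester methyl group to give 2-(benzyloxy)-4-methoxy-6-pentylbenzoic acid F5, which lacks the free ortho-hydroxyl that promotes decarboxylation. BnBr, K2CO3 and DMF then esterify F5 and come back to the route at 13.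

## Further compounds

F1 | step 13 | [5-(benzyloxy)-2-(methoxycarbonyl)-3-pentylphenyl]boronic acid | CCCCCc1cc(OCc2ccccc2)cc(B(O)O)c1C(=O)OC
F2 | step 11 | benzyl 2-(benzyloxy)-5-formyl-4-methoxy-6-pentylbenzoate | CCCCCc1c(C=O)c(OC)cc(OCc2ccccc2)c1C(=O)OCc1ccccc1
F3 | step 11 | benzyl 2-(benzyloxy)-5-(formyloxy)-4-methoxy-6-pentylbenzoate | CCCCCc1c(OC=O)c(OC)cc(OCc2ccccc2)c1C(=O)OCc1ccccc1
F4 | step 8 | methyl 2-(benzyloxy)-4-methoxy-6-pentylbenzoate | CCCCCc1cc(OC)cc(OCc2ccccc2)c1C(=O)OC
F5 | step 8 | 2-(benzyloxy)-4-methoxy-6-pentylbenzoic acid | CCCCCc1cc(OC)cc(OCc2ccccc2)c1C(=O)O
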